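**Retrosynthetic overview**

1. Labels: Ca = the CH carrying 2-methylprop-1-enyl on C3 of quinolone A; Cb = ring-fusion CH; Cc = ring-fusion OCH on C3 of quinolone B; Cq = C(CH3)2; ring A = pyran O–C4(A)=C3(A)–Ca–Cb–Cc; ring B = pyran O–C4(B)=C3(B)–Cc–Cb–Cq.
2. Feature: Ca is a methine flanked by C3 of quinolone A, an alkenyl group and Cb, which is the pattern left when an alkenyl nucleophile adds to the quinone methide made from a 4-hydroxyquinolone and an aldehyde. Ca–C3(A) and Ca–alkenyl are therefore cut together, giving 4-hydroxy-1-methylquinolin-2-one, 3-formyl-N-methylflindersine and 2-methylprop-1-enylboronic acid.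
3. Ring A is cut last at O–Cc: acid adds the 4-OH of quinolone A across the Cb=Cc alkene, and the Ca centre controls Cb and Cc.
4. The aldehyde comes from N-methylflindersine (the same hydroxyquinolone plus 3-methylbut-2-enal, Knoevenagel then oxa-6π closure) by bromohydrin formation, dehydration to the C3 alkenyl bromide and palladium-catalysed formylation.
5. Ring order: ring B first (step 1), ring A last (step 6); both quinolone bicycles are bought.

Key step: step 5

Assumption: the (R) enantiomer of 3,3'-dibromo-BINOL is written for the (S) configuration at Ca on the basis of the closed transition-state model; if the first run shows the opposite sense, the (S) catalyst takes its place with nothing else changed.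

**Route**

Step 1
Reactants: 1 4-hydroxy-1-methylquinolin-2(1H)-one; 2 3-methylbut-2-enal
Product: 4 N-methylflindersine (2,2,6-trimethyl-2,6-dihydro-5H-pyrano[3,2-c]quinolin-5-one), via prenylidene dione 3 (not isolated)
Conditions: pyridine, MgSO4, 110 °C
Reagents that add atoms: none
Why: Knoevenagel condensation at C3 of the hydroxyquinolone gives the 1-oxatriene 3, whose oxa-6π electrocyclisation closes ring B, a long-established entry to flindersine-type 2H-pyranoquinolinones.

Step 2
Reactants: 4 N-methylflindersine
Product: 5 rac-(3R,4S)-3-bromo-4-hydroxy-2,2,6-trimethyl-3,4-dihydro-2H-pyrano[3,2-c]quinolin-5(6H)-one (trans bromohydrin)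
Conditions: NBS, THF/H2O (4:1), 0 °C to rt
Reagents that add atoms: N-bromosuccinimide, O=C1CCC(=O)N1Br; water, O
Why: Bromohydrin formation, in which water opens the bromonium ion anti at C4 (the carbon whose cation is stabilised through the ring oxygen), so that bromine ends on C3; both centres are racemic and are removed in step 3.

Step 3
Reactants: 5 trans bromohydrin
Product: 6 3-bromo-2,2,6-trimethyl-2,6-dihydro-5H-pyrano[3,2-c]quinolin-5-one
Conditions: TsOH·H2O (10 mol%), toluene, reflux, Dean–Stark
Reagents that add atoms: none
Why: Acid-catalysed E1 dehydration, in which the C4 hydroxyl ionises to the oxygen-stabilised cation that can lose a proton only from C3, restoring the alkene with bromine on C3 as in the standard preparation of 3-bromo-2H-chromenes from chromanol bromohydrins.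

Step 4
Reactants: 6 3-bromo-N-methylflindersine
Product: 7 3-formyl-N-methylflindersine (2,2,6-trimethyl-5-oxo-5,6-dihydro-2H-pyrano[3,2-c]quinoline-3-carbaldehyde)
Conditions: Pd(OAc)2 (2 mol%), di(1-adamantyl)-n-butylphosphine (6 mol%), CO/H2 (1:1, 5 bar), N,N,N',N'-tetramethylethylenediamine, toluene, 100 °C
Reagents that add atoms: carbon monoxide, [C-]#[O+]
Why: Palladium-catalysed reductive carbonylation of an alkenyl bromide with synthesis gas (oxidative addition, CO insertion, hydrogenolysis of the acylpalladium) should give the enal and leave the lactam and the pyran untouched.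

Step 5
Reactants: 1 4-hydroxy-1-methylquinolin-2(1H)-one; 7 3-formyl-N-methylflindersine; 8 2-methylprop-1-enylboronic acid
Product: 11 3-[(1S)-1-(4-hydroxy-1-methyl-2-oxo-1,2-dihydroquinolin-3-yl)-3-methylbut-2-en-1-yl]-2,2,6-trimethyl-2,6-dihydro-5H-pyrano[3,2-c]quinolin-5-one, via quinone methide 9 (not isolated), via pyran isomer 10 (not isolated)
Conditions: 8 (2.5 equiv), (R)-3,3'-dibromo-1,1'-bi-2-naphthol (20 mol%), 4 Å MS, toluene/ClCH2CH2Cl (1:1), 60 °C
Reagents that add atoms: none
Why: Proposed new method: Knoevenagel condensation of C3 of 1 with the formyl group of 7, assisted by the boron Lewis acid and the acidic diol, gives the 3-alkylidenequinoline-2,4-dione 9, which rests as its oxa-6π valence isomer 10 and reopens at 60 °C; 8 exchanges onto the chiral diol, the boron binds a dione carbonyl oxygen of 9, the 2-methylprop-1-enyl group migrates to Ca through a closed six-membered chair transition state, and the dione rearomatises to the 4-hydroxyquinolone. The closest known reaction type is the chiral-biphenol-catalysed condensation of phenols, aldehydes and alkenylboronates through ortho-quinone methides, together with BINOL-catalysed conjugate addition of alkenylboronates to enones; new here are the hydroxyquinolone-derived methide and its extension by the flindersine alkene. No ring is closed in 11: the pyran of 10 arises by 6π electrocyclisation only as a reservoir and is opened again. Ca is set by the axially chiral boronate, which blocks one face of the boron-bound s-cis enone; either alkylidene isomer is expected to react through the carbonyl lying trans to the pyranyl group, so that the same face of Ca is attacked. The step needs 1,4-addition at Ca over 1,6-addition at Cc, over Michael addition of 1 to the enal carbon Cc of 7 and over capture of 9 by a second molecule of 1: delivery from boron on the carbonyl oxygen can reach only Ca, Cc is shielded by quinolone B and Cq and deactivated by the donor oxygen of ring B, and the methide should be consumed within the boron complex in which it forms.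

Step 6
Reactants: 11 the (S)-configured hydroxyquinolone adduct
Product: 12 target CNP0210533.1: hexacycle in which rings A and B share the Cb–Cc bond, Ca (S) carries 2-methylprop-1-enyl trans to Cq, and Cb (S) and Cc (R) carry cis hydrogens
Conditions: 10-camphorsulfonic acid (20 mol%), CH2Cl2, 0 °C to rt
Reagents that add atoms: none
Why: Brønsted-acid hydroalkoxylation (Markovnikov 6-endo addition of the enolic 4-OH across the dienol-ether alkene), in which protonation at Cb gives the Cc cation stabilised as an oxocarbenium through the oxygen of ring B and the hydroxyl of quinolone A closes ring A cis-fused; because protonation at Cb and C–O formation at Cc are reversible, the fixed Ca centre should steer Cb and Cc to the diastereomer with the alkenyl group trans to Cq.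

**Compound list**

1 | 4-hydroxy-1-methylquinolin-2(1H)-one | Cn1c(=O)cc(O)c2ccccc21 | starting material
2 | 3-methylbut-2-enal | CC(C)=CC=O | starting material
3 | 1-methyl-3-(3-methylbut-2-en-1-ylidene)quinoline-2,4(1H,3H)-dione | CC(C)=CC=C1C(=O)c2ccccc2N(C)C1=O | intermediate (not isolated)
4 | N-methylflindersine | CC1(C)C=Cc2c(O1)c1ccccc1n(C)c2=O | intermediate
5 | rac-(3R,4S)-3-bromo-4-hydroxy-2,2,6-trimethyl-3,4-dihydro-2H-pyrano[3,2-c]quinolin-5(6H)-one (racemic, one enantiomer drawn) | CC1(C)Oc2c([C@H](O)[C@H]1Br)c(=O)n(C)c1ccccc21 | intermediate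
6 | 3-bromo-N-methylflindersine | CC1(C)Oc2c(C=C1Br)c(=O)n(C)c1ccccc21 | intermediate
7 | 3-formyl-N-methylflindersine | CC1(C)Oc2c(C=C1C=O)c(=O)n(C)c1ccccc21 | intermediate
8 | 2-methylprop-1-enylboronic acid | CC(C)=CB(O)O | starting material
9 | 1-methyl-3-[(2,2,6-trimethyl-5-oxo-5,6-dihydro-2H-pyrano[3,2-c]quinolin-3-yl)methylidene]quinoline-2,4(1H,3H)-dione (alkene geometry not fixed) | CN1C(=O)C(=CC2=Cc3c(OC2(C)C)c2ccccc2n(C)c3=O)C(=O)c2ccccc21 | intermediate (not isolated)
10 | 2H-pyran valence isomer of 9 (ring A closed by O–Cc, Ca=Cb double bond, racemic at Cc) | CC1(C)Oc2c(c(=O)n(C)c3ccccc23)C2Oc3c(C=C12)c(=O)n(C)c1ccccc31 | intermediate (not isolated)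
11 | 3-[(1S)-1-(4-hydroxy-1-methyl-2-oxo-1,2-dihydroquinolin-3-yl)-3-methylbut-2-en-1-yl]-2,2,6-trimethyl-2,6-dihydro-5H-pyrano[3,2-c]quinolin-5-one | CC(C)=C[C@@H](C1=Cc2c(OC1(C)C)c1ccccc1n(C)c2=O)c1c(O)c2ccccc2n(C)c1=O | intermediate
12 | CNP0210533.1 (Ca S, Cb S, Cc R) | CC(C)=C[C@@H]1c2c(c3ccccc3n(C)c2=O)O[C@H]2c3c(c4ccccc4n(C)c3=O)OC(C)(C)[C@@H]12 | target

Total step count: 6
Longest linear sequence: 6 steps (1 → 4 → 5 → 6 → 7 → 11 → 12)

**Steps most likely to fail**

1. Step 5 (key step). The resting pyran isomer may reopen too slowly, so that higher temperature is needed and facial selectivity erodes. Uncatalysed alkenyl transfer from the achiral boronic acid, protodeboronation, or capture of the methide by a second hydroxyquinolone may compete.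
   Fallback, known chemistry, from 7 back to 11: 2-methylprop-1-enylmagnesium bromide in THF at −78 °C would add to the aldehyde of 7 to give the racemic dienyl carbinol F1. Bi(OTf)3-catalysed dehydrative C3-alkylation of 1 with F1 in ClCH2CH2Cl at rt is the known Friedel–Crafts-type alkylation of 4-hydroxyquinolones and 4-hydroxycoumarins with secondary allylic alcohols. Capture of the allyl cation at Ca keeps the chromene-type conjugation of ring B and should give the racemic adduct F2; capture at Cc or at the dimethyl terminus is this fallback's own open point. Preparative HPLC on a chiral stationary phase would then deliver the (S)-enantiomer, which is 11.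

2. Step 6. The acid may also protonate the 2-methylprop-1-enyl alkene, so that the same hydroxyl closes onto its tertiary carbon instead of Cc; equilibration to the desired Cb/Cc diastereomer may also stay incomplete.
   Fallback, from 1 and 7 back to 12: the alkenyl group is carried through the ring closure as a less basic surrogate. Step 5 run with (E)-prop-1-enylboronic acid in place of 8 should give the propenyl adduct F3. Its disubstituted alkene would give only a secondary cation, so 10-camphorsulfonic acid should close ring A selectively to the propenyl hexacycle F4. Cross-metathesis of F4 in neat 2-methylbut-2-ene at 40 °C with (1,3-dimesitylimidazolidin-2-ylidene)(2-isopropoxybenzylidene)ruthenium dichloride, the second-generation Hoveyda–Grubbs catalyst, would turn propenyl into 2-methylprop-1-enyl and arrive at 12.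

3. Step 4. Hydrodebromination by a palladium hydride may outrun CO insertion at the hindered alkenylpalladium and return 4.
   Fallback, from 6 back to 7: methoxycarbonylation without hydrogen (Pd(OAc)2, 1,1'-bis(diphenylphosphino)ferrocene, CO 1 atm, MeOH, Et3N, DMF, 70 °C) should give the methyl ester F5. Reduction with i-Bu2AlH in CH2Cl2 at −78 °C would give the allylic alcohol F6, and MnO2 in CH2Cl2 would oxidise it to 7.

**Further compounds**

F1 | step 5 | 3-(1-hydroxy-3-methylbut-2-en-1-yl)-2,2,6-trimethyl-2,6-dihydro-5H-pyrano[3,2-c]quinolin-5-one (racemic) | CC(C)=CC(O)C1=Cc2c(OC1(C)C)c1ccccc1n(C)c2=O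
F2 | step 5 | racemate of 11 | CC(C)=CC(C1=Cc2c(OC1(C)C)c1ccccc1n(C)c2=O)c1c(O)c2ccccc2n(C)c1=O
F3 | step 6 | 3-[(1S,2E)-1-(4-hydroxy-1-methyl-2-oxo-1,2-dihydroquinolin-3-yl)but-2-en-1-yl]-2,2,6-trimethyl-2,6-dihydro-5H-pyrano[3,2-c]quinolin-5-one | C/C=C/[C@@H](C1=Cc2c(OC1(C)C)c1ccccc1n(C)c2=O)c1c(O)c2ccccc2n(C)c1=O
F4 | step 6 | analogue of 12 with (E)-prop-1-enyl on Ca in place of 2-methylprop-1-enyl (Ca S, Cb S, Cc R) | C/C=C/[C@@H]1c2c(c3ccccc3n(C)c2=O)O[C@H]2c3c(c4ccccc4n(C)c3=O)OC(C)(C)[C@@H]12
F5 | step 4 | methyl 2,2,6-trimethyl-5-oxo-5,6-dihydro-2H-pyrano[3,2-c]quinoline-3-carboxylate | CC1(C)Oc2c(C=C1C(=O)OC)c(=O)n(C)c1ccccc21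
F6 | step 4 | 3-(hydroxymethyl)-2,2,6-trimethyl-2,6-dihydro-5H-pyrano[3,2-c]quinolin-5-one | CC1(C)Oc2c(C=C1CO)c(=O)n(C)c1ccccc21
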